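**Retrosynthetic overview**
- Last operation: neutral removal of two O-benzyl groups from the 2',4'-di-O-benzyl flavone.
- Pyranone ring (the only ring made; both benzene rings are bought intact): O1–C2 bond closed by oxidative oxa-cyclisation of a 2'-hydroxychalcone.
- Chalcone C–C bond: Claisen–Schmidt union of 2-hydroxy-3,4,5,6-tetramethoxyacetophenone with 2,4-bis(benzyloxy)-5-methoxybenzaldehyde.
- Phenolic C–O bond of that acetophenone (the future O1–C8a bond): ketone-directed C–H oxygenation of 2,3,4,5-tetramethoxyacetophenone at its single aromatic C–H (the new step).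
- Acetophenone from 1,2,3,4-tetramethoxybenzene by Friedel–Crafts acetylation; aldehyde from 2,4-dihydroxy-5-methoxybenzaldehyde by benzylation.

Assumption: the target has no stereocentre, so it is made as the single achiral compound drawn; 1,2,3,4-tetramethoxybenzene and 2,4-dihydroxy-5-methoxybenzaldehyde are taken as inexpensive catalogue compounds.

**Route**

Step 1
Reactants: 1 1,2,3,4-tetramethoxybenzene
Product: 2 1-(2,3,4,5-tetramethoxyphenyl)ethan-1-one
Conditions: Ac2O (1.5 equiv), Bi(OTf)3 (5 mol%), MeNO2, 50 °C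
Reagents that add atoms: acetic anhydride, CC(=O)OC(C)=O
Why: Friedel–Crafts acylation at one of the two equivalent free positions of the electron-rich ring (para to the 2-OMe, ortho to the 4-OMe), with a catalytic metal triflate instead of stoichiometric AlCl3 so that the methoxy group next to the new ketone is not cleaved by chelation, and with the deactivating acetyl group stopping a second acylation.

Step 2
Reactants: 2 1-(2,3,4,5-tetramethoxyphenyl)ethan-1-one
Product: 4 1-(2-hydroxy-3,4,5,6-tetramethoxyphenyl)ethan-1-one, via aryl trifluoroacetate 3 (not isolated)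
Conditions: Pd(TFA)2 (10 mol%), K2S2O8 (2 equiv), TFA/TFAA 9:1, 50 °C; then aq NaHCO3, rt
Reagents that add atoms: trifluoroacetic acid, OC(=O)C(F)(F)F
Why: Proposed new method: ketone-directed Pd(II)/Pd(IV) C–H trifluoroacetoxylation of a penta-substituted tetra-alkoxyarene whose single aromatic C–H is flanked by the acyl group and a methoxy group, in which the acetyl oxygen binds electrophilic Pd(TFA)+, concerted metalation–deprotonation at C6 (ortho to 5-OMe, para to 3-OMe, the only C–H, so regiochemistry is unambiguous) gives a five-membered palladacycle, persulfate oxidises it to Pd(IV), C–O reductive elimination releases the electron-poor ester 3 that resists over-oxidation (the ring being further protected because the ketone is hydrogen-bonded or protonated in TFA), and bicarbonate work-up unmasks the chelated phenol 4; the closest known reaction type is the Pd- or Ru-catalysed ketone-directed ortho-hydroxylation of simple mono- and disubstituted aryl ketones with persulfate or iodine(III) oxidants in TFA/TFAA, not yet shown on a fully substituted, oxidation-prone polymethoxyarene with a doubly flanked C–H.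

Step 3
Reactants: 5 2,4-dihydroxy-5-methoxybenzaldehyde
Product: 6 2,4-bis(benzyloxy)-5-methoxybenzaldehyde
Conditions: BnBr (2.3 equiv), K2CO3 (3 equiv), DMF, 60 °C
Reagents that add atoms: benzyl bromide, BrCc1ccccc1
Why: Williamson ether synthesis (SN2 of both phenoxides on benzyl bromide), with warming and excess reagent to bring the hydrogen-bonded 2-OH to completion, giving benzyl ethers that survive the basic and oxidative steps and leave under neutral hydrogenolysis.

Step 4
Reactants: 4 1-(2-hydroxy-3,4,5,6-tetramethoxyphenyl)ethan-1-one, 6 2,4-bis(benzyloxy)-5-methoxybenzaldehyde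
Product: 7 (E)-3-[2,4-bis(benzyloxy)-5-methoxyphenyl]-1-(2-hydroxy-3,4,5,6-tetramethoxyphenyl)prop-2-en-1-one
Conditions: KOH (50% aq), EtOH, rt, 48 h; then 1 M HCl
Reagents that add atoms: none
Why: Claisen–Schmidt condensation in which the methyl-ketone enolate of phenoxide 4 adds to the non-enolisable aldehyde 6 and E1cB dehydration gives the conjugated enone as the thermodynamically preferred E isomer, the only stereo-element of the route and one that is erased in step 5.

Step 5
Reactants: 7 (E)-3-[2,4-bis(benzyloxy)-5-methoxyphenyl]-1-(2-hydroxy-3,4,5,6-tetramethoxyphenyl)prop-2-en-1-one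
Product: 8 2-[2,4-bis(benzyloxy)-5-methoxyphenyl]-5,6,7,8-tetramethoxy-4H-chromen-4-one
Conditions: I2 (10 mol%), DMSO, 120 °C; aq Na2S2O3 work-up
Reagents that add atoms: none
Why: Iodine-catalysed oxidative cyclisation of a 2'-hydroxychalcone (I2/DMSO flavone synthesis), in which the only free hydroxyl adds 6-endo to the β-carbon to form the O1–C2 bond and iodine, regenerated from HI by DMSO, takes the ring to the γ-pyrone oxidation level, so only the 5,6,7,8-tetramethoxyflavone can form.

Step 6
Reactants: 8 2-[2,4-bis(benzyloxy)-5-methoxyphenyl]-5,6,7,8-tetramethoxy-4H-chromen-4-one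
Product: 9 2-(2,4-dihydroxy-5-methoxyphenyl)-5,6,7,8-tetramethoxy-4H-chromen-4-one
Conditions: H2 (1 atm), 10% Pd/C, EtOAc–MeOH 1:1, rt
Reagents that add atoms: none
Why: Catalytic hydrogenolysis of the two aryl benzyl ethers under neutral conditions, which leaves the five methyl ethers and the vinylogous-ester C2=C3 bond untouched and avoids the acid- or base-induced ring opening and re-closure through the 2'-OH that could scramble the flavone.

**Compound list**

1 | 1,2,3,4-tetramethoxybenzene | COc1ccc(OC)c(OC)c1OC | starting material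
2 | 1-(2,3,4,5-tetramethoxyphenyl)ethan-1-one | CC(=O)c1cc(OC)c(OC)c(OC)c1OC | intermediate
3 | 2-acetyl-3,4,5,6-tetramethoxyphenyl 2,2,2-trifluoroacetate (not isolated) | CC(=O)c1c(OC(=O)C(F)(F)F)c(OC)c(OC)c(OC)c1OC | intermediate
4 | 1-(2-hydroxy-3,4,5,6-tetramethoxyphenyl)ethan-1-one | CC(=O)c1c(O)c(OC)c(OC)c(OC)c1OC | intermediate
5 | 2,4-dihydroxy-5-methoxybenzaldehyde | COc1cc(C=O)c(O)cc1O | starting material
6 | 2,4-bis(benzyloxy)-5-methoxybenzaldehyde | COc1cc(C=O)c(OCc2ccccc2)cc1OCc1ccccc1 | intermediate
7 | (E)-3-[2,4-bis(benzyloxy)-5-methoxyphenyl]-1-(2-hydroxy-3,4,5,6-tetramethoxyphenyl)prop-2-en-1-one | COc1cc(/C=C/C(=O)c2c(O)c(OC)c(OC)c(OC)c2OC)c(OCc2ccccc2)cc1OCc1ccccc1 | intermediate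
8 | 2-[2,4-bis(benzyloxy)-5-methoxyphenyl]-5,6,7,8-tetramethoxy-4H-chromen-4-one | COc1cc(-c2cc(=O)c3c(OC)c(OC)c(OC)c(OC)c3o2)c(OCc2ccccc2)cc1OCc1ccccc1 | intermediate
9 | 2-(2,4-dihydroxy-5-methoxyphenyl)-5,6,7,8-tetramethoxy-4H-chromen-4-one (achiral) | COc1cc(-c2cc(=O)c3c(OC)c(OC)c(OC)c(OC)c3o2)c(O)cc1O | target

**Step count and risks**

Total step count: 6. Longest linear sequence: 5 steps (1 → 2 → 4 → 7 → 8 → 9, steps 1, 2, 4, 5 and 6); step 3 is the side branch.

Three steps most likely to fail:

Step 2 (the proposed new C–H oxygenation). The tetramethoxy ring may be oxidised by persulfate, or palladation at the doubly flanked C–H may be too slow. The fallback uses known chemistry and sets out from 2: Baeyer–Villiger oxidation (m-CPBA, NaHCO3, CH2Cl2, rt; the electron-rich aryl group migrates) gives 2,3,4,5-tetramethoxyphenyl acetate F1. A Fries rearrangement (BF3·OEt2, AcOH, 90 °C) can deliver the acetyl group only to the single free ortho position and comes back to the route at 4, at the cost of one extra step.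

Step 4 (Claisen–Schmidt condensation). The ketone is di-ortho-substituted and the aldehyde is electron-rich and ortho-substituted, so the condensation may stall. The fallback sets out from 6 and 4 and replaces the aldol by an acyl-transfer sequence. Pinnick oxidation of 6 (NaClO2, NaH2PO4, 2-methyl-2-butene, t-BuOH/H2O) gives 2,4-bis(benzyloxy)-5-methoxybenzoic acid F2. Esterification of the phenol of 4 with it (EDC, DMAP, CH2Cl2) gives 2-acetyl-3,4,5,6-tetramethoxyphenyl 2,4-bis(benzyloxy)-5-methoxybenzoate F3. Baker–Venkataraman rearrangement (KOH, pyridine, 50 °C) gives 1-[2,4-bis(benzyloxy)-5-methoxyphenyl]-3-(2-hydroxy-3,4,5,6-tetramethoxyphenyl)propane-1,3-dione F4. Acid-catalysed cyclodehydration (TsOH cat., toluene, 80 °C; only ring A carries a free OH) comes back to the route at 8, bypassing 7.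

Step 5 (I2/DMSO cyclisation). Hot HI/I2 may cleave a benzyl ether or the 5-OMe, or iodinate the B ring. The fallback sets out from 7 and separates ring closure from oxidation. Base-mediated oxa-Michael isomerisation (NaOAc, EtOH, reflux) gives rac-2-[2,4-bis(benzyloxy)-5-methoxyphenyl]-5,6,7,8-tetramethoxy-2,3-dihydro-4H-chromen-4-one F5. Iodine-free dehydrogenation (Pd(TFA)2 cat., DMSO, O2, 80 °C) comes back to the route at 8.

Further compounds
F1 | step 2 | 2,3,4,5-tetramethoxyphenyl acetate | CC(=O)Oc1cc(OC)c(OC)c(OC)c1OC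
F2 | step 4 | 2,4-bis(benzyloxy)-5-methoxybenzoic acid | COc1cc(C(=O)O)c(OCc2ccccc2)cc1OCc1ccccc1
F3 | step 4 | 2-acetyl-3,4,5,6-tetramethoxyphenyl 2,4-bis(benzyloxy)-5-methoxybenzoate | COc1cc(C(=O)Oc2c(C(C)=O)c(OC)c(OC)c(OC)c2OC)c(OCc2ccccc2)cc1OCc1ccccc1
F4 | step 4 | 1-[2,4-bis(benzyloxy)-5-methoxyphenyl]-3-(2-hydroxy-3,4,5,6-tetramethoxyphenyl)propane-1,3-dione | COc1cc(C(=O)CC(=O)c2c(O)c(OC)c(OC)c(OC)c2OC)c(OCc2ccccc2)cc1OCc1ccccc1
F5 | step 5 | rac-2-[2,4-bis(benzyloxy)-5-methoxyphenyl]-5,6,7,8-tetramethoxy-2,3-dihydro-4H-chromen-4-one (racemic) | COc1cc(C2CC(=O)c3c(OC)c(OC)c(OC)c(OC)c3O2)c(OCc2ccccc2)cc1OCc1ccccc1
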